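**Retrosynthetic overview**
1. The last skeletal bond is the ester C–O between the primary CH2OH of the hydroxy-acid half and the acrylic acid of the butenolide half (acylation, then global deprotection).
2. Both halves come from one spiro-carbonate cyclohexane. Carbonate methanolysis gives the diol (alcohol partner). The same diol, by lactonisation of C4–CH2OH onto the C5 carboxyl and dehydration to C4=C5, gives the butenolide acid (acid partner).
3. The strategy rests on the hydroxy-acid cyclohexane ring: C1 = CH–iPr, C4 = carbinol, C5 = CH–CO2H, C6 = CH–acrylate, i.e. four contiguous stereocentres C4–C5–C6–C1 beside the unsubstituted C2–C3 unit. This is the pattern of an endo Diels–Alder adduct of a C1–C4 diene and a C5=C6 dienophile.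
4. Key disconnection: bonds C4–C5 and C6–C1, by iminium-catalysed [4+2] of a (Z)-alkylidene cyclic carbonate diene (C4 already a protected carbinol) with a 4-oxobut-2-enoate. C5-CHO then becomes CO2tBu, C2=C3 is saturated, and C6-ester is taken via CHO to the (E)-acrylate by HWE.
5. Ring order: dioxolanone (on the diene, Ag/CO2) → carbocycle (Diels–Alder) → butenolide lactone (after carbonate removal).

Key step: step 6

**Remarks**
- Ring locants used throughout: C1 = CH–iPr, C2, C3, C4 = oxygen-bearing quaternary carbon with its CH2O arm, C5, C6. β is the ring face carrying the C1 isopropyl group. In every ring compound the C4–CH2O arm and the C5 carbon substituent are β; the C4–O bond and the C6 carbon substituent are α.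
- Assumption: the C6 carboxyl of the dienophile is carried as a benzyl ester rather than a simple alkyl ester. It must later be unmasked and reduced while the cyclic carbonate and a C5 tert-butyl ester stay intact; hydrogenolysis followed by borane reduction does this, whereas a hydride reduction of an alkyl ester would not spare the carbonate.
- Taken as commercial: the (5R)-imidazolidinone hydrochloride, (triisopropylsiloxy)methyl chloride, tert-butyl diethylphosphonoacetate, benzyl (triphenylphosphoranylidene)acetate and aqueous 2,2-dimethoxyacetaldehyde.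

**Route**

Step 1
Reactants: 1 3-methylbut-1-yne
Product: 3 (E)-1-iodo-3-methylbut-1-ene, via (E)-diisobutyl(3-methylbut-1-en-1-yl)alane 2 (not isolated)
Conditions: DIBAL-H, hexane, 50 °C (sealed); then I2, THF, −50 °C → rt
Reagents that add atoms: iodine, II
Why: Zweifel hydroalumination–iodination: syn Al–H addition puts aluminium on the terminal carbon and iodinolysis of the C–Al bond with retention should give the E-iodide.

Step 2
Reactants: 3 (E)-1-iodo-3-methylbut-1-ene; 4 prop-2-yn-1-ol
Product: 5 (E)-6-methylhept-4-en-2-yn-1-ol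
Conditions: PdCl2(PPh3)2 (2 mol%), CuI (4 mol%), Et3N, THF, rt
Reagents that add atoms: none
Why: Sonogashira sp2–sp coupling of an alkenyl iodide with a terminal alkyne proceeds with retention of the E geometry and tolerates the free alcohol.

Step 3
Reactants: 5 (E)-6-methylhept-4-en-2-yn-1-ol
Product: 6 (Z)-4-[(E)-4-methylpent-2-en-1-ylidene]-1,3-dioxolan-2-one
Conditions: AgOAc (5 mol%), DavePhos (5 mol%), CO2 (20 bar), MeCN, rt
Reagents that add atoms: carbon dioxide, O=C=O
Why: Silver-catalysed carboxylative cyclisation of a propargylic alcohol: the alkyl carbonate adds 5-exo-dig anti to silver across the alkyne and protodemetalation leaves the alkenyl chain cis to the ring oxygen, i.e. the Z enol carbonate.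

Step 4
Reactants: 7 benzyl (triphenylphosphoranylidene)acetate; 8 2,2-dimethoxyacetaldehyde
Product: 9 benzyl (E)-4,4-dimethoxybut-2-enoate
Conditions: CH2Cl2, rt (aldehyde as 60% aq. solution)
Reagents that add atoms: none
Why: Wittig olefination with a stabilised ylide should give the E-enoate under thermodynamic control of the oxaphosphetane.

Step 5
Reactants: 9 benzyl (E)-4,4-dimethoxybut-2-enoate
Product: 10 benzyl (E)-4-oxobut-2-enoate
Conditions: Amberlyst-15, acetone/H2O, rt
Reagents that add atoms: water, O
Why: Acid-catalysed acetal hydrolysis frees the enal; the benzyl ester and the E alkene are not affected.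

Step 6
Reactants: 6 (Z)-4-[(E)-4-methylpent-2-en-1-ylidene]-1,3-dioxolan-2-one; 10 benzyl (E)-4-oxobut-2-enoate
Product: 13 benzyl (5S,8S,9R,10S)-10-formyl-2-oxo-8-(propan-2-yl)-1,3-dioxaspiro[4.5]dec-6-ene-9-carboxylate, via enal iminium chloride 11 (not isolated), via cycloadduct iminium chloride 12 (not isolated)
Conditions: (5R)-5-benzyl-2,2,3-trimethylimidazolidin-4-one·HCl (20 mol%), MeCN/H2O 95:5, −10 °C → rt
Reagents that add atoms: none
Why: Proposed new method: the amine salt condenses with 10 to the LUMO-lowered (E)-iminium ion 11, which undergoes a concerted, asynchronous [4+2] cycloaddition with s-cis 6, and hydrolysis of adduct iminium 12 returns the catalyst; the closest known reaction is the imidazolidinone-catalysed Diels–Alder of enals with 1-acyloxybutadienes, the new element being the fully substituted enol-carbonate terminus that becomes a quaternary carbinol carbon. The cyclohexene ring is closed by this suprafacial cycloaddition, with C6–C1 (iminium β-carbon to the CH–iPr terminus) more advanced than C4–C5. C5/C6 come out trans from the E dienophile (CHO β, CO2Bn α); C1 and C4 follow from the endo position of the iminium under the diene together with the diene geometry (iPr and CH2O outside, hence both β; carbonate oxygen tied inside, hence α). The absolute sense comes from the (5R)-benzyl group, which covers the Si face at the β-carbon (CO2Bn > Cα > H) so that the diene adds to the Re face. The step needs ortho regiochemistry (oxygenated terminus to the formyl-bearing carbon), which is secured because the less hindered CH–iPr terminus attacks the iminium β-carbon while positive charge builds at the oxygen-substituted tertiary terminus, and endo selectivity, secured by the iminium being the dominant activating group. The hindered, protonated catalyst should not acylate on the enol carbonate, and the α-branched product aldehyde should not form an enamine, so the β-carbonate is not eliminated.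

Step 7
Reactants: 13 the Diels–Alder aldehyde
Product: 14 (5S,8S,9R,10S)-9-(benzyloxycarbonyl)-2-oxo-8-(propan-2-yl)-1,3-dioxaspiro[4.5]dec-6-ene-10-carboxylic acid (13 with C5 CHO → CO2H)
Conditions: NaClO2, NaH2PO4, 2-methylbut-2-ene, t-BuOH/H2O, 0 °C
Reagents that add atoms: sodium chlorite, [Na+].[O-]Cl=O
Why: Pinnick oxidation works at pH 3–4, so the base-sensitive β-carbonate aldehyde is oxidised without epimerisation or elimination, and the scavenger protects the ring alkene from HOCl.

Step 8
Reactants: 14 the C5 acid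
Product: 15 9-benzyl 10-tert-butyl 2-oxo-8-(propan-2-yl)-1,3-dioxaspiro[4.5]dec-6-ene-9,10-dicarboxylate (C5 CO2tBu; configuration as 13)
Conditions: Cl3CC(=NH)OtBu, BF3·OEt2 (cat.), CH2Cl2/cyclohexane, rt
Reagents that add atoms: tert-butyl 2,2,2-trichloroacetimidate, CC(C)(C)OC(=N)C(Cl)(Cl)Cl
Why: Acid-catalysed tert-butylation with the trichloroacetimidate esterifies the hindered acid without base, so the β-carbonate is not eliminated.

Step 9
Reactants: 15 the cyclohexene diester
Product: 16 9-benzyl 10-tert-butyl 2-oxo-8-(propan-2-yl)-1,3-dioxaspiro[4.5]decane-9,10-dicarboxylate (C2–C3 saturated)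
Conditions: H2 (1 atm), [Ir(cod)(PCy3)(py)]PF6 (5 mol%), CH2Cl2, rt
Reagents that add atoms: none
Why: Homogeneous hydrogenation with Crabtree's catalyst saturates the hindered cis-disubstituted alkene without hydrogenolysis of the allylic carbonate C–O bond or of the benzyl ester; no stereocentre is formed or touched.

Step 10
Reactants: 16 the saturated benzyl ester
Product: 17 10-(tert-butoxycarbonyl)-2-oxo-8-(propan-2-yl)-1,3-dioxaspiro[4.5]decane-9-carboxylic acid (C6 CO2H)
Conditions: H2 (1 atm), 10% Pd/C, EtOAc, rt
Reagents that add atoms: none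
Why: Hydrogenolysis of the benzyl ester; with the ring now saturated the carbonate is no longer allylic, and the tert-butyl ester is inert.

Step 11
Reactants: 17 the C6 acid
Product: 18 tert-butyl 9-(hydroxymethyl)-2-oxo-8-(propan-2-yl)-1,3-dioxaspiro[4.5]decane-10-carboxylate (C6 CH2OH)
Conditions: BH3·SMe2, THF, 0 °C → rt; MeOH quench, aqueous work-up
Reagents that add atoms: none
Why: Borane reduces a carboxylic acid through its acyloxyborane much faster than it attacks a tert-butyl ester or a cyclic carbonate, so only the C6 carboxyl is reduced.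

Step 12
Reactants: 18 the C6 alcohol
Product: 19 tert-butyl 9-formyl-2-oxo-8-(propan-2-yl)-1,3-dioxaspiro[4.5]decane-10-carboxylate (C6 CHO)
Conditions: Dess–Martin periodinane, NaHCO3, CH2Cl2, rt
Reagents that add atoms: none
Why: Dess–Martin oxidation under buffered, non-basic conditions; the C6 formyl group is trans to both neighbours (all-equatorial), so C6 is in its stable configuration.

Step 13
Reactants: 20 tert-butyl 2-(diethoxyphosphoryl)acetate
Product: 22 tert-butyl 2-(diethoxyphosphoryl)-3-[(triisopropylsilyl)oxy]propanoate (racemic), via sodium phosphonoacetate carbanion 21 (not isolated)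
Conditions: NaH, THF, 0 °C; then iPr3SiOCH2Cl, 0 °C → rt
Reagents that add atoms: (triisopropylsiloxy)methyl chloride, ClCO[Si](C(C)C)(C(C)C)C(C)C
Why: C-Alkylation of the stabilised phosphonoacetate carbanion with a reactive α-chloro ether installs the silyl-protected hydroxymethyl group in one operation.

Step 14
Reactants: 19 the C6 aldehyde; 22 the silyloxymethyl phosphonate
Product: 24 tert-butyl 9-[(E)-3-tert-butoxy-3-oxo-2-{[(triisopropylsilyl)oxy]methyl}prop-1-en-1-yl]-2-oxo-8-(propan-2-yl)-1,3-dioxaspiro[4.5]decane-10-carboxylate, via sodium phosphonate carbanion 23 (not isolated)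
Conditions: 22, NaH, THF, 0 °C; then 19, 0 °C → rt
Reagents that add atoms: none
Why: Horner–Wadsworth–Emmons olefination with an α-substituted phosphonoacetate; reversible addition to the α-branched aldehyde should place the ring carbon trans to the ester, giving the C6 (E)-CH=C(CH2OTIPS)CO2tBu unit, and the weakly basic phosphonate anion should not deprotonate C5.

Step 15
Reactants: 24 the spiro-carbonate acrylate
Product: 25 tert-butyl (E)-3-[2-(tert-butoxycarbonyl)-3-hydroxy-3-(hydroxymethyl)-6-(propan-2-yl)cyclohexyl]-2-{[(triisopropylsilyl)oxy]methyl}prop-2-enoate (C4 OH α, C4 CH2OH β)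
Conditions: K2CO3 (0.2 equiv), MeOH, 0 °C
Reagents that add atoms: none
Why: Base-catalysed methanolysis of the five-membered carbonate is fast at 0 °C, whereas the tert-butyl ester resists attack by the freed primary alkoxide and carbonate/methoxide is too weak a base for E1cB at C5; the diol should be used at once.

Step 16
Reactants: 25 the diol
Product: 26 cis-fused hydroxy-γ-lactone (lactone C4–CH2–O–C(=O)–C5, tertiary C4–OH α retained, acrylate tert-butyl ester and silyl ether unchanged)
Conditions: CSA (0.2 equiv), toluene, 50 °C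
Reagents that add atoms: none
Why: Acid-catalysed intramolecular transesterification (5-exo) of the cis-disposed CH2OH and C5 ester closes the γ-lactone; the acrylate tert-butyl ester has no hydroxyl within reach and should survive catalytic acid.

Step 17
Reactants: 26 the hydroxy-lactone
Product: 27 tert-butyl (E)-3-[1-oxo-6-(propan-2-yl)-1,3,4,5,6,7-hexahydro-2-benzofuran-7-yl]-2-{[(triisopropylsilyl)oxy]methyl}prop-2-enoate (butenolide C4=C5; iPr and side chain trans)
Conditions: Burgess reagent, toluene, 60 °C
Reagents that add atoms: none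
Why: Burgess dehydration of the tertiary alcohol by syn elimination: the C5–H is cis to the C4–OH and is the most acidic β-hydrogen, so the conjugated butenolide should form.

Step 18
Reactants: 27 the butenolide tert-butyl ester
Product: 28 (E)-3-[1-oxo-6-(propan-2-yl)-1,3,4,5,6,7-hexahydro-2-benzofuran-7-yl]-2-{[(triisopropylsilyl)oxy]methyl}prop-2-enoic acid
Conditions: TFA/CH2Cl2 (1:4), 0 °C → rt
Reagents that add atoms: none
Why: Acidolysis of the tert-butyl ester (loss of isobutene); a primary triisopropylsilyl ether should survive brief anhydrous TFA and the butenolide is acid-stable.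

Step 19
Reactants: 28 the butenolide acid; 25 the diol
Product: 30 bis(tert-butyl ester) bis(triisopropylsilyl ether) of the target, via Yamaguchi mixed anhydride 29 (not isolated)
Conditions: 2,4,6-Cl3C6H2COCl, Et3N, THF, rt; then 25, DMAP, toluene, rt
Reagents that add atoms: none
Why: Yamaguchi esterification: DMAP-mediated acyl transfer from the mixed anhydride should acylate only the primary C4–CH2OH of 25 with the acrylic acid of 28, the tertiary C4–OH being too hindered.

Step 20
Reactants: 30 the protected target
Product: 32 CNP0071646.2 (target), via bis(triisopropylsilyl) ether diacid 31 (not isolated)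
Conditions: TFA/CH2Cl2 (1:2), 0 °C → rt; evaporate; HF·pyridine, THF, 0 °C → rt
Reagents that add atoms: none
Why: Acidolysis of both tert-butyl esters followed by fluoride cleavage of both silyl ethers, all under acidic conditions, so the acrylate ester link, the butenolide and the β-hydroxy acid (whose tertiary cation is destabilised by its neighbours) should not be affected.

**Compound list**
1 | 3-methylbut-1-yne | CC(C)C#C | starting material
2 | (E)-diisobutyl(3-methylbut-1-en-1-yl)alane | CC(C)/C=C/[Al](CC(C)C)CC(C)C | intermediate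
3 | (E)-1-iodo-3-methylbut-1-ene | CC(C)/C=C/I | intermediate
4 | prop-2-yn-1-ol | C#CCO | starting material
5 | (E)-6-methylhept-4-en-2-yn-1-ol | CC(C)/C=C/C#CCO | intermediate
6 | (Z)-4-[(E)-4-methylpent-2-en-1-ylidene]-1,3-dioxolan-2-one | CC(C)/C=C/C=C1\OC(=O)OC1 | intermediate
7 | benzyl (triphenylphosphoranylidene)acetate | O=C(C=P(c1ccccc1)(c1ccccc1)c1ccccc1)OCc1ccccc1 | starting material
8 | 2,2-dimethoxyacetaldehyde | COC(OC)C=O | starting material
9 | benzyl (E)-4,4-dimethoxybut-2-enoate | COC(OC)/C=C/C(=O)OCc1ccccc1 | intermediate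
10 | benzyl (E)-4-oxobut-2-enoate | O=C/C=C/C(=O)OCc1ccccc1 | intermediate
11 | enal iminium chloride ((E)-iminium of 10 on (5R)-5-benzyl-2,2,3-trimethylimidazolidin-4-one) | CN1C(=O)[C@@H](Cc2ccccc2)/[N+](=C\C=C\C(=O)OCc2ccccc2)C1(C)C.[Cl-] | intermediate
12 | cycloadduct iminium chloride (13 with C5 CH=N+ of the catalyst in place of CHO) | CC(C)[C@H]1C=C[C@@](OC(=O)O2)(C2)[C@@H](C=[N+]3[C@H](Cc4ccccc4)C(=O)N(C)C3(C)C)[C@@H]1C(=O)OCc1ccccc1.[Cl-] | intermediate
13 | benzyl (5S,8S,9R,10S)-10-formyl-2-oxo-8-(propan-2-yl)-1,3-dioxaspiro[4.5]dec-6-ene-9-carboxylate (C1 iPr β; C4 spiro-carbonate, CH2O β, O α; C5 CHO β; C6 CO2Bn α; C2=C3) | CC(C)[C@H]1C=C[C@@](OC(=O)O2)(C2)[C@@H](C=O)[C@@H]1C(=O)OCc1ccccc1 | intermediate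
14 | 9-(benzyloxycarbonyl)-2-oxo-8-(propan-2-yl)-1,3-dioxaspiro[4.5]dec-6-ene-10-carboxylic acid (configuration as 13) | CC(C)[C@H]1C=C[C@@](OC(=O)O2)(C2)[C@@H](C(=O)O)[C@@H]1C(=O)OCc1ccccc1 | intermediate
15 | 9-benzyl 10-tert-butyl 2-oxo-8-(propan-2-yl)-1,3-dioxaspiro[4.5]dec-6-ene-9,10-dicarboxylate | CC(C)[C@H]1C=C[C@@](OC(=O)O2)(C2)[C@@H](C(=O)OC(C)(C)C)[C@@H]1C(=O)OCc1ccccc1 | intermediate
16 | 9-benzyl 10-tert-butyl 2-oxo-8-(propan-2-yl)-1,3-dioxaspiro[4.5]decane-9,10-dicarboxylate | CC(C)[C@H]1CC[C@@](OC(=O)O2)(C2)[C@@H](C(=O)OC(C)(C)C)[C@@H]1C(=O)OCc1ccccc1 | intermediate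
17 | 10-(tert-butoxycarbonyl)-2-oxo-8-(propan-2-yl)-1,3-dioxaspiro[4.5]decane-9-carboxylic acid | CC(C)[C@H]1CC[C@@](OC(=O)O2)(C2)[C@@H](C(=O)OC(C)(C)C)[C@@H]1C(=O)O | intermediate
18 | tert-butyl 9-(hydroxymethyl)-2-oxo-8-(propan-2-yl)-1,3-dioxaspiro[4.5]decane-10-carboxylate | CC(C)[C@H]1CC[C@@](OC(=O)O2)(C2)[C@@H](C(=O)OC(C)(C)C)[C@@H]1CO | intermediate
19 | tert-butyl 9-formyl-2-oxo-8-(propan-2-yl)-1,3-dioxaspiro[4.5]decane-10-carboxylate | CC(C)[C@H]1CC[C@@](OC(=O)O2)(C2)[C@@H](C(=O)OC(C)(C)C)[C@@H]1C=O | intermediate
20 | tert-butyl 2-(diethoxyphosphoryl)acetate | CCOP(=O)(OCC)CC(=O)OC(C)(C)C | starting material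
21 | sodium phosphonoacetate carbanion (sodium salt of 20) | CCOP(=O)(OCC)[CH-]C(=O)OC(C)(C)C.[Na+] | intermediate
22 | tert-butyl 2-(diethoxyphosphoryl)-3-[(triisopropylsilyl)oxy]propanoate (racemic) | CCOP(=O)(OCC)C(CO[Si](C(C)C)(C(C)C)C(C)C)C(=O)OC(C)(C)C | intermediate
23 | sodium phosphonate carbanion (sodium salt of 22) | CCOP(=O)(OCC)[C-](CO[Si](C(C)C)(C(C)C)C(C)C)C(=O)OC(C)(C)C.[Na+] | intermediate
24 | tert-butyl 9-[(E)-3-tert-butoxy-3-oxo-2-{[(triisopropylsilyl)oxy]methyl}prop-1-en-1-yl]-2-oxo-8-(propan-2-yl)-1,3-dioxaspiro[4.5]decane-10-carboxylate (spiro-carbonate with C5 CO2tBu and C6 (E)-CH=C(CH2OTIPS)CO2tBu) | CC(C)[C@H]1CC[C@@](OC(=O)O2)(C2)[C@@H](C(=O)OC(C)(C)C)[C@@H]1/C=C(\CO[Si](C(C)C)(C(C)C)C(C)C)C(=O)OC(C)(C)C | intermediate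
25 | diol (C4 OH α, C4 CH2OH β) with C5 CO2tBu and C6 (E)-acrylate | CC(C)[C@H]1CC[C@@](O)(CO)[C@@H](C(=O)OC(C)(C)C)[C@@H]1/C=C(\CO[Si](C(C)C)(C(C)C)C(C)C)C(=O)OC(C)(C)C | intermediate
26 | cis-fused hydroxy-γ-lactone (C4–CH2–O–C(=O)–C5; C4 OH α) | CC(C)[C@H]1CC[C@@]2(O)COC(=O)[C@H]2[C@@H]1/C=C(\CO[Si](C(C)C)(C(C)C)C(C)C)C(=O)OC(C)(C)C | intermediate
27 | tert-butyl (E)-3-[1-oxo-6-(propan-2-yl)-1,3,4,5,6,7-hexahydro-2-benzofuran-7-yl]-2-{[(triisopropylsilyl)oxy]methyl}prop-2-enoate (iPr and side chain trans) | CC(C)(C)OC(=O)/C(=C/[C@H]1C2=C(CC[C@@H]1C(C)C)COC2=O)CO[Si](C(C)C)(C(C)C)C(C)C | intermediate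
28 | (E)-3-[1-oxo-6-(propan-2-yl)-1,3,4,5,6,7-hexahydro-2-benzofuran-7-yl]-2-{[(triisopropylsilyl)oxy]methyl}prop-2-enoic acid | OC(=O)/C(=C/[C@H]1C2=C(CC[C@@H]1C(C)C)COC2=O)CO[Si](C(C)C)(C(C)C)C(C)C | intermediate
29 | Yamaguchi mixed anhydride (28 acylated on its carboxyl by the 2,4,6-trichlorobenzoyl group) | O=C(OC(=O)/C(=C/[C@H]1C2=C(CC[C@@H]1C(C)C)COC2=O)CO[Si](C(C)C)(C(C)C)C(C)C)c1c(Cl)cc(Cl)cc1Cl | intermediate
30 | bis(tert-butyl ester) bis(triisopropylsilyl ether) of the target (ester between C4–CH2OH of 25 and the carboxyl of 28) | CC(C)[C@H]1CC[C@@](O)(COC(=O)/C(=C/[C@H]2C3=C(CC[C@@H]2C(C)C)COC3=O)CO[Si](C(C)C)(C(C)C)C(C)C)[C@@H](C(=O)OC(C)(C)C)[C@@H]1/C=C(\CO[Si](C(C)C)(C(C)C)C(C)C)C(=O)OC(C)(C)C | intermediate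
31 | bis(triisopropylsilyl) ether diacid (target with both allylic OH groups still silylated) | CC(C)[C@H]1CC[C@@](O)(COC(=O)/C(=C/[C@H]2C3=C(CC[C@@H]2C(C)C)COC3=O)CO[Si](C(C)C)(C(C)C)C(C)C)[C@@H](C(=O)O)[C@@H]1/C=C(\CO[Si](C(C)C)(C(C)C)C(C)C)C(=O)O | intermediate
32 | CNP0071646.2 | CC(C)[C@H]1CC[C@@](O)(COC(=O)/C(=C/[C@H]2C3=C(CC[C@@H]2C(C)C)COC3=O)CO)[C@@H](C(=O)O)[C@@H]1/C=C(\CO)C(=O)O | target

**Step count**
Total: 20 steps. Longest linear sequence: 17 steps (1 → 3 → 5 → 6 → 13 → 14 → 15 → 16 → 17 → 18 → 19 → 24 → 25 → 26 → 27 → 28 → 30 → 32).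

**Steps most likely to fail**

Step 6 (Proposed new method). The cycloaddition may be slow at the fully substituted enol-carbonate terminus, so that aminolysis or hydrolysis of the enol carbonate, or polymerisation of the enal, overtakes it. Regio-, endo or facial control could also erode at this hindered terminus. The fallback sets out from 6 and 10 and gives up asymmetric catalysis for a thermal cycloaddition followed by classical resolution. Heating 6 with 10 in toluene, or holding them under high pressure at room temperature, is an ordinary Diels–Alder reaction of a 1-acyloxydiene with a doubly activated dienophile. It should give the racemic endo adduct, rac-13 F1. Pinnick oxidation as in step 7 then gives the racemic acid, rac-14 F2. Crystallisation with the enantiomer of 1-phenylethylamine that gives the less soluble salt with 14 should separate the diastereomeric salts, the wanted one being the 1-phenylethylammonium salt of 14 F3 (one trial run settles the choice of amine). Acidification frees 14, where the route is rejoined.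

Step 14. Addition of the α-branched phosphonate anion to the doubly flanked aldehyde may be slow, which would allow loss of silanolate from the anion (retro-oxa-Michael) and erosion of the E/Z ratio. The fallback sets out from 19 and builds the acrylate by addition and allylic transposition instead of olefination. Vinylalumination of 19 with [1-(tert-butoxycarbonyl)vinyl]diisobutylalane (from tert-butyl propiolate, DIBAL-H and NMO in THF) should give the Morita–Baylis–Hillman-type allylic alcohol F4 as a mixture of carbinol epimers. Treatment with NBS/Me2S should convert it with SN2′ transposition into the thermodynamic allylic bromide, tert-butyl (Z)-2-(bromomethyl)enoate F5, in which the ring carbon is trans to the ester. Silver(I) oxide in aqueous acetone should hydrolyse the bromide to the primary allylic alcohol F6. Silylation with TIPSCl and imidazole gives 24, where the route is rejoined.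

Step 3. Carboxylative cyclisation of a primary propargylic alcohol lacking gem-dialkyl substitution may stall, and the enol carbonate may be lost by hydrolysis or oligomerisation under the basic, pressurised conditions. The fallback sets out from 5 and moves the carbonate carbon onto the substrate before cyclisation. Boc2O with catalytic DMAP should give tert-butyl (E)-6-methylhept-4-en-2-yn-1-yl carbonate F7. Gold(I) catalysis (Ph3PAuNTf2, CH2Cl2, rt) then promotes 5-exo-dig attack of the carbonyl oxygen anti to gold with loss of isobutene, which should give the same Z-alkylidene carbonate 6, where the route is rejoined.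

**Further compounds**
F1 | step 6 | rac-13, racemic endo adduct (one enantiomer drawn) | CC(C)[C@H]1C=C[C@@](OC(=O)O2)(C2)[C@@H](C=O)[C@@H]1C(=O)OCc1ccccc1
F2 | step 6 | rac-14, racemic acid (one enantiomer drawn) | CC(C)[C@H]1C=C[C@@](OC(=O)O2)(C2)[C@@H](C(=O)O)[C@@H]1C(=O)OCc1ccccc1
F3 | step 6 | 1-phenylethylammonium salt of 14 (one amine enantiomer, its stereocentre left unspecified in the SMILES) | CC(C)[C@H]1C=C[C@@](OC(=O)O2)(C2)[C@@H](C(=O)[O-])[C@@H]1C(=O)OCc1ccccc1.CC([NH3+])c1ccccc1
F4 | step 14 | Morita–Baylis–Hillman-type alcohol, C6 CH(OH)C(=CH2)CO2tBu (carbinol epimers) | CC(C)[C@H]1CC[C@@](OC(=O)O2)(C2)[C@@H](C(=O)OC(C)(C)C)[C@@H]1C(O)C(=C)C(=O)OC(C)(C)C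
F5 | step 14 | allylic bromide, C6 (Z)-CH=C(CH2Br)CO2tBu | CC(C)[C@H]1CC[C@@](OC(=O)O2)(C2)[C@@H](C(=O)OC(C)(C)C)[C@@H]1/C=C(\CBr)C(=O)OC(C)(C)C
F6 | step 14 | allylic alcohol, C6 (E)-CH=C(CH2OH)CO2tBu | CC(C)[C@H]1CC[C@@](OC(=O)O2)(C2)[C@@H](C(=O)OC(C)(C)C)[C@@H]1/C=C(\CO)C(=O)OC(C)(C)C
F7 | step 3 | tert-butyl (E)-6-methylhept-4-en-2-yn-1-yl carbonate | CC(C)/C=C/C#CCOC(=O)OC(C)(C)C
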